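The readings are calculated on assumed constants; the scatter is artificial.

Late in this flask I ask how much catalyst the impurity has left to work with: on the list of suspects, free catalyst + impurity goes one way to spent catalyst, one for one.

| flask | substrate | coupling partner | free catalyst | impurity | remark |
|---|---|---|---|---|---|
| Tuesday's | 0.20 M | 1 M | 2 mM | 1.1 mM | the very flask that is asked about, followed so far |
| Saturday's | 0.40 M | 1 M | 2 mM | 1.1 mM | run made earlier |
| flask | 0.20 M | 1.00 M | 2.0 mM | 1.1 mM |  |

- Tuesday's (time / h: product / %, substrate / %): 2.00: 1.6, 97.9; 4.00: 4.3, 95.7; 10.0: 8.8, 90.5; 25.0: 19.1, 79.1
- Saturday's (time / h: product / %, substrate / %): 4.00: 1.8, 96.8; 8.00: 5.7, 95.1; 20.0: 11.2, 88.5; 50.0: 24.4, 76.0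

(scatter of a reading: 0.5 percentage points)

- on the list of suspects stand: free catalyst + impurity -> spent catalyst; catalyst intermediate C <-> free catalyst + product; coupling partner + catalyst intermediate A -> catalyst intermediate B; catalyst intermediate B -> by-product + catalyst intermediate C; substrate + free catalyst <-> catalyst intermediate A
- no earlier run changes the charge of free catalyst; that part of a forecast is a guess
- no earlier run changes the charge of coupling partner; that part of a forecast is a guess

* apparent order in coupling partner when 50 % of the substrate are converted (percent change of the rate of making product for one percent more coupling partner charged)
* apparent order in free catalyst when 50 % of the substrate are converted (percent change of the rate of making product for one percent more free catalyst charged)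

The asked point of 50 % lies beyond Tuesday's last reading of 19.1 % product, and neither run changes the free catalyst or the coupling partner, so both orders are reckonings of mine. I suppose that the 1.1 mM of impurity is consumed by then and that, at fixed conversion, the rate follows the catalyst still alive. The order in free catalyst is then the slope of ln(live catalyst) against ln(catalyst charged).

Which inputs must be known well? My slope contains neither the scatter of 0.5 percentage points in the readings nor the substrate charge. The impurity charge does: a relative error in it comes back in the order multiplied by impurity over surviving catalyst, 1.22. An error in the catalyst charge comes back with the same factor and opposite sign. So these two charges carry the number: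

f = 1 − impurity charge / free catalyst charge = 0.450

n = d ln(f × charge) / d ln(charge) = 1/f = 2.22

Here f is the live fraction, the share of the charged catalyst that outlasts the impurity. For the coupling partner I guess an order of 1, since it enters by a single step with catalyst intermediate A, and no run tests this.

The forecast says 2.1 for free catalyst, a little below my 2.22, and 0.7 for coupling partner, below my guess, “reduced if C or release limits turnover”.

The flask gives 2.2 in free catalyst and 0.97 in coupling partner.

    free catalyst + impurity → spent catalyst (k = 1.48 /M/s)
    catalyst intermediate C ⇌ free catalyst + product (K = 0.0772 M, k = 0.0205 /s)
    coupling partner + catalyst intermediate A → catalyst intermediate B (k = 0.00218 /M/s)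
    catalyst intermediate B → by-product + catalyst intermediate C (k = 0.00311 /s)
    substrate + free catalyst ⇌ catalyst intermediate A (K = 2.93 /M, k = 0.0831 /M/s)

At the asked conversion, reached after 3.82 d, spent catalyst holds 55.0 % of the catalyst, which leaves 45.0 % outside it, the f = 0.450 of this flask. The reaction of free catalyst with impurity is the largest single effect on the order in free catalyst. This flask, run without that reaction, loses no catalyst to spent catalyst, so there f is 1 and 1/f is 1. The order in free catalyst in that run is 1.0.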